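**Retrosynthetic overview**

1. The three acetates and the free 13-OH come from a tetraol by boronate-masked acetylation; C13 is set last by chelation-controlled addition of CH2=CHMgBr to a C13 methyl ketone next to the C12 alkoxide.
2. 8α-OH and 9α-H come from syn hydroboration of a Δ8(9) alkene; the C9–C11 bond comes from a Shapiro vinyllithium (bicyclic C9 ketone) opening an (R)-epoxide whose C12 is bought as methyl (R)-glycerate acetonide.
3. The trans-decalin ketone comes from radical 6-endo closure of ring A (C4 radical from the isopropenyl group onto a vinyl sulfone), which also creates the gem-dimethyl carbon.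
4. Key disconnection: the C10–C1 bond and the quaternary C10 (carrying C20 as CHO) by Claisen rearrangement of the allyl enol ether of 6-(hydroxymethylene)carvone, anti to the C5 isopropenyl group.
5. Ring order: ring B is bought with (R)-(−)-carvone, ring A is closed second (step 4). Stereocontrol runs C5 → C10 → C8/C9 and C12 → C13.

Assumption: labdane atom numbering (C1–C20) is used for all intermediates, and sulfone 3 is taken as a catalogue reagent.

**Route**

Step 1
Reactants: 1 (R)-(−)-carvone
Product: 2 (5S,6Z)-6-(hydroxymethylidene)-2-methyl-5-(prop-1-en-2-yl)cyclohex-2-en-1-one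
Conditions: LiN(i-Pr)2, THF, −78 °C; HCO2CH2CF3, −78 °C to rt; 1 M HCl
Reagents that add atoms: 2,2,2-trifluoroethyl formate, O=COCC(F)(F)F
Why: Kinetic deprotonation at the only enolisable α′ position (C10) and Claisen-type formylation with the activated formate give the stable enolised β-keto aldehyde, the bought C5 stereocentre being untouched.

Step 2
Reactants: 2 (5S,6Z)-6-(hydroxymethylidene)-2-methyl-5-(prop-1-en-2-yl)cyclohex-2-en-1-one; 3 3-bromo-2-(phenylsulfonyl)prop-1-ene
Product: 5 (1S,6S)-3-methyl-2-oxo-1-[2-(phenylsulfonyl)prop-2-en-1-yl]-6-(prop-1-en-2-yl)cyclohex-3-ene-1-carbaldehyde, via allyl enol ether 4 (not isolated)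
Conditions: K2CO3, acetone, rt; then PhMe, 110 °C
Reagents that add atoms: none
Why: O-Allylation of the vinylogous acid gives an allyl vinyl ether whose [3,3]-sigmatropic Claisen rearrangement forms the C10–C1 bond anti to the pseudoaxial isopropenyl group at C5, setting the quaternary C10 with the formyl carbon (C20) cis to C4 (any C-alkylated material is the same product).

Step 3
Reactants: 5 (1S,6S)-3-methyl-2-oxo-1-[2-(phenylsulfonyl)prop-2-en-1-yl]-6-(prop-1-en-2-yl)cyclohex-3-ene-1-carbaldehyde
Product: 6 (5S,6S)-6-(hydroxymethyl)-2-methyl-6-[2-(phenylsulfonyl)prop-2-en-1-yl]-5-(prop-1-en-2-yl)cyclohex-2-en-1-one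
Conditions: LiAlH(O-t-Bu)3, THF, −78 °C
Reagents that add atoms: none
Why: Chemoselective hydride reduction, the bulky aluminium hydride reducing the aldehyde much faster than the hindered conjugated ketone or the vinyl sulfone; no stereocentre is formed.

Step 4
Reactants: 6 (5S,6S)-6-(hydroxymethyl)-2-methyl-6-[2-(phenylsulfonyl)prop-2-en-1-yl]-5-(prop-1-en-2-yl)cyclohex-2-en-1-one
Product: 7 (4aS,8aS)-8a-(hydroxymethyl)-2,5,5-trimethyl-7-(phenylsulfonyl)-4a,5,6,7,8,8a-hexahydronaphthalen-1(4H)-one (C7 epimers)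
Conditions: Fe(acac)3 (30 mol %), PhSiH3, EtOH/(CH2OH)2, 60 °C
Reagents that add atoms: none
Why: Iron-hydride hydrogen-atom transfer to the isopropenyl group gives the tertiary C4 radical, which closes ring A by a polarity-matched 6-endo Giese addition to the vinyl sulfone terminus, creating the gem-dimethyl carbon and, because C1 and C4 are already trans on ring B, a trans-decalin.

Step 5
Reactants: 7 (4aS,8aS)-8a-(hydroxymethyl)-2,5,5-trimethyl-7-(phenylsulfonyl)-4a,5,6,7,8,8a-hexahydronaphthalen-1(4H)-one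
Product: 8 (4aS,8aS)-8a-(hydroxymethyl)-2,5,5-trimethyloctahydronaphthalen-1(2H)-one (C2 epimers)
Conditions: Li, NH3(l)/THF, t-BuOH, −78 °C; NH4Cl
Reagents that add atoms: none
Why: Dissolving-metal (Birch-type) reduction turns the enone into the saturated ketone via its enolate and cleaves the C–S bond of the alkyl phenyl sulfone in the same flask; C8 forms as an epimer mixture that is erased in step 10.

Step 6
Reactants: 8 (4aS,8aS)-8a-(hydroxymethyl)-2,5,5-trimethyloctahydronaphthalen-1(2H)-one
Product: 9 2,4,6-triisopropylbenzenesulfonylhydrazone of 8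
Conditions: 2,4,6-(i-Pr)3C6H2SO2NHNH2, HCl (cat.), THF, rt
Reagents that add atoms: 2,4,6-triisopropylbenzenesulfonyl hydrazide, CC(C)c1cc(C(C)C)c(S(=O)(=O)NN)c(C(C)C)c1
Why: Acid-catalysed hydrazone condensation, which works for 2,2,6-trisubstituted cyclohexanones of this type, prepares the Shapiro reaction without touching a stereocentre.

Step 7
Reactants: 10 methyl (R)-2,2-dimethyl-1,3-dioxolane-4-carboxylate
Product: 12 (R)-1-(2,2-dimethyl-1,3-dioxolan-4-yl)ethan-1-one, via Weinreb amide 11 (not isolated)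
Conditions: MeNH(OMe)·HCl, i-PrMgCl, THF, −20 °C; then MeMgBr, 0 °C; aq. NH4Cl
Reagents that add atoms: methylmagnesium bromide, C[Mg]Br
Why: Weinreb ketone synthesis (amide made in the flask, then Grignard addition) stops at the methyl ketone and at low temperature does not enolise the bought C12 stereocentre.

Step 8
Reactants: 12 (R)-1-(2,2-dimethyl-1,3-dioxolan-4-yl)ethan-1-one
Product: 13 (R)-3,3-dimethoxybutane-1,2-diol
Conditions: MeOH, HC(OMe)3, TsOH (cat.), rt; NaHCO3
Reagents that add atoms: methanol, CO; trimethyl orthoformate, COC(OC)OC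
Why: Acid-catalysed transketalisation masks the ketone as a dimethyl ketal (inert to organolithium and borane) and frees the diol, the ketal also shutting off enolisation at C12.

Step 9
Reactants: 13 (R)-3,3-dimethoxybutane-1,2-diol
Product: 14 (R)-2-(1,1-dimethoxyethyl)oxirane
Conditions: NaH, N-tosylimidazole, THF, 0 °C to rt
Reagents that add atoms: none
Why: Selective sulfonylation of the primary alkoxide followed by intramolecular Williamson displacement (one-pot diol-to-epoxide) leaves the C12–O bond intact, so C12 is retained.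

Step 10
Reactants: 9 2,4,6-triisopropylbenzenesulfonylhydrazone of 8; 14 (R)-2-(1,1-dimethoxyethyl)oxirane
Product: 16 (12R)-13,13-dimethoxy-14,15-dinorlabd-8-ene-12,20-diol, via vinyllithium 15 (not isolated)
Conditions: n-BuLi (3.3 equiv), THF, −78 to 0 °C; then 14, BF3·OEt2 (promoter), −78 °C; aq. NH4Cl
Reagents that add atoms: none
Why: Shapiro reaction of the trisylhydrazone (deprotonation is possible only at C8) gives the C9 vinyllithium, which opens the Lewis-acid-activated epoxide at its primary carbon C11, joining the two bought stereochemical series without creating a stereocentre.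

Step 11
Reactants: 16 (12R)-13,13-dimethoxy-14,15-dinorlabd-8-ene-12,20-diol
Product: 17 (12R)-13,13-dimethoxy-12,20-bis(triethylsilyloxy)-14,15-dinorlabd-8-ene
Conditions: Et3SiCl, imidazole, DMAP (cat.), DMF, 40 °C
Reagents that add atoms: chlorotriethylsilane, CC[Si](Cl)(CC)CC
Why: Silyl ether formation removes the free hydroxyls that could deliver borane intramolecularly and places a bulky group on the β face above the alkene; no stereocentre is touched.

Step 12
Reactants: 17 (12R)-13,13-dimethoxy-12,20-bis(triethylsilyloxy)-14,15-dinorlabd-8-ene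
Product: 19 (12R)-8α,12,20-trihydroxy-14,15-dinorlabdan-13-one, via silyl-protected 8-ol 18 (not isolated)
Conditions: BH3·THF, THF, 0 to 25 °C; NaOH, H2O2; then 2 M HCl, THF, rt
Reagents that add atoms: hydrogen peroxide, OO; water, O
Why: Hydroboration–oxidation adds H and OH syn across the tetrasubstituted alkene from the α face (the β face is shielded by the axial C10 silyloxymethyl group) with boron at the less hindered C8, setting 8α-OH and 9α-H under control of C10, and the acid then cleaves both silyl ethers and the ketal.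

Step 13
Reactants: 19 (12R)-8α,12,20-trihydroxy-14,15-dinorlabdan-13-one
Product: 20 (12R,13R)-labd-14-ene-8α,12,13,20-tetraol
Conditions: CH2=CHMgBr (6 equiv), THF, −78 to 0 °C; aq. NH4Cl
Reagents that add atoms: vinylmagnesium bromide, C=C[Mg]Br
Why: Cram-chelate controlled Grignard addition, magnesium bridging the ketone and the adjacent C12 alkoxide so that the vinyl group adds anti to the C11 substituent and sets C13 as the (12R,13R) diol.

Step 14
Reactants: 20 (12R,13R)-labd-14-ene-8α,12,13,20-tetraol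
Product: 23 (12R,13R)-12,13-dihydroxylabd-14-ene-8α,20-diyl diacetate, via boronate 21 (not isolated), via diacetyl boronate 22 (not isolated)
Conditions: PhB(OH)2, PhMe, reflux (−H2O); Ac2O, Et3N, DMAP, 60 °C; pinacol, rt
Reagents that add atoms: acetic anhydride, CC(=O)OC(C)=O
Why: A cyclic phenylboronate forms only at the vicinal 12,13-diol and masks it while DMAP-catalysed acylation esterifies the primary 20-OH and the tertiary 8-OH, and transesterification with pinacol then frees the diol.

Step 15
Reactants: 23 (12R,13R)-12,13-dihydroxylabd-14-ene-8α,20-diyl diacetate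
Product: 24 (12R,13R)-13-hydroxylabd-14-ene-8α,12,20-triyl triacetate
Conditions: Ac2O, pyridine, DMAP (cat.), 0 °C
Reagents that add atoms: acetic anhydride, CC(=O)OC(C)=O
Why: DMAP-catalysed acylation at 0 °C acetylates the secondary 12-OH far faster than the hindered tertiary allylic 13-OH, giving the target.

**Compound list**

1 | (R)-(−)-carvone | CC1=CC[C@H](CC1=O)C(C)=C | starting material
2 | (5S,6Z)-6-(hydroxymethylidene)-2-methyl-5-(prop-1-en-2-yl)cyclohex-2-en-1-one | CC1=CC[C@@H](C(C)=C)/C(=C/O)C1=O | intermediate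
3 | 3-bromo-2-(phenylsulfonyl)prop-1-ene | C=C(CBr)S(=O)(=O)c1ccccc1 | starting material
4 | (5S,6Z)-2-methyl-6-({[2-(phenylsulfonyl)prop-2-en-1-yl]oxy}methylidene)-5-(prop-1-en-2-yl)cyclohex-2-en-1-one (allyl enol ether) | CC1=CC[C@@H](C(C)=C)/C(=C/OCC(=C)S(=O)(=O)c2ccccc2)C1=O | intermediate
5 | (1S,6S)-3-methyl-2-oxo-1-[2-(phenylsulfonyl)prop-2-en-1-yl]-6-(prop-1-en-2-yl)cyclohex-3-ene-1-carbaldehyde | CC1=CC[C@@H](C(C)=C)[C@](C=O)(CC(=C)S(=O)(=O)c2ccccc2)C1=O | intermediate
6 | (5S,6S)-6-(hydroxymethyl)-2-methyl-6-[2-(phenylsulfonyl)prop-2-en-1-yl]-5-(prop-1-en-2-yl)cyclohex-2-en-1-one | CC1=CC[C@@H](C(C)=C)[C@](CO)(CC(=C)S(=O)(=O)c2ccccc2)C1=O | intermediate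
7 | (4aS,8aS)-8a-(hydroxymethyl)-2,5,5-trimethyl-7-(phenylsulfonyl)-4a,5,6,7,8,8a-hexahydronaphthalen-1(4H)-one, C7 epimers | CC1=CC[C@H]2C(C)(C)CC(S(=O)(=O)c3ccccc3)C[C@]2(CO)C1=O | intermediate
8 | (4aS,8aS)-8a-(hydroxymethyl)-2,5,5-trimethyloctahydronaphthalen-1(2H)-one, C2 epimers | CC1CC[C@H]2C(C)(C)CCC[C@]2(CO)C1=O | intermediate
9 | 2,4,6-triisopropylbenzenesulfonylhydrazone of 8 | CC1CC[C@H]2C(C)(C)CCC[C@]2(CO)C1=NNS(=O)(=O)c1c(C(C)C)cc(C(C)C)cc1C(C)C | intermediate
10 | methyl (R)-2,2-dimethyl-1,3-dioxolane-4-carboxylate | COC(=O)[C@H]1COC(C)(C)O1 | starting material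
11 | (R)-N-methoxy-N,2,2-trimethyl-1,3-dioxolane-4-carboxamide (Weinreb amide) | CON(C)C(=O)[C@H]1COC(C)(C)O1 | intermediate
12 | (R)-1-(2,2-dimethyl-1,3-dioxolan-4-yl)ethan-1-one | CC(=O)[C@H]1COC(C)(C)O1 | intermediate
13 | (R)-3,3-dimethoxybutane-1,2-diol | COC(C)(OC)[C@H](O)CO | intermediate
14 | (R)-2-(1,1-dimethoxyethyl)oxirane | COC(C)(OC)[C@H]1CO1 | intermediate
15 | C9 vinyllithium of the decalin (lithium alkoxide at C20) | CC1=C([Li])[C@@]2(CO[Li])CCCC(C)(C)[C@@H]2CC1 | intermediate
16 | (12R)-13,13-dimethoxy-14,15-dinorlabd-8-ene-12,20-diol | COC(C)(OC)[C@H](O)CC1=C(C)CC[C@H]2C(C)(C)CCC[C@]12CO | intermediate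
17 | (12R)-13,13-dimethoxy-12,20-bis(triethylsilyloxy)-14,15-dinorlabd-8-ene | COC(C)(OC)[C@H](O[Si](CC)(CC)CC)CC1=C(C)CC[C@H]2C(C)(C)CCC[C@]12CO[Si](CC)(CC)CC | intermediate
18 | (12R)-13,13-dimethoxy-12,20-bis(triethylsilyloxy)-14,15-dinorlabdan-8α-ol | COC(C)(OC)[C@H](O[Si](CC)(CC)CC)C[C@@H]1[C@@]2(CO[Si](CC)(CC)CC)CCCC(C)(C)[C@@H]2CC[C@@]1(C)O | intermediate
19 | (12R)-8α,12,20-trihydroxy-14,15-dinorlabdan-13-one | CC(=O)[C@H](O)C[C@@H]1[C@@]2(CO)CCCC(C)(C)[C@@H]2CC[C@@]1(C)O | intermediate
20 | (12R,13R)-labd-14-ene-8α,12,13,20-tetraol | C=C[C@@](C)(O)[C@H](O)C[C@@H]1[C@@]2(CO)CCCC(C)(C)[C@@H]2CC[C@@]1(C)O | intermediate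
21 | 12,13-O-phenylboronate of 20 | C=C[C@@]1(C)OB(c2ccccc2)O[C@@H]1C[C@@H]1[C@@]2(CO)CCCC(C)(C)[C@@H]2CC[C@@]1(C)O | intermediate
22 | 8,20-di-O-acetyl-12,13-O-phenylboronate | C=C[C@@]1(C)OB(c2ccccc2)O[C@@H]1C[C@@H]1[C@@]2(COC(C)=O)CCCC(C)(C)[C@@H]2CC[C@@]1(C)OC(C)=O | intermediate
23 | (12R,13R)-12,13-dihydroxylabd-14-ene-8α,20-diyl diacetate | C=C[C@@](C)(O)[C@H](O)C[C@@H]1[C@@]2(COC(C)=O)CCCC(C)(C)[C@@H]2CC[C@@]1(C)OC(C)=O | intermediate
24 | (12R,13R)-13-hydroxylabd-14-ene-8α,12,20-triyl triacetate | C=C[C@@](C)(O)[C@@H](C[C@@H]1[C@@]2(COC(C)=O)CCCC(C)(C)[C@@H]2CC[C@@]1(C)OC(C)=O)OC(C)=O | target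

**Step count and risks**

Total steps: 15. Longest linear sequence: 12 (steps 1–6 and 10–15).

Most likely to fail, step 4 (radical 6-endo closure of ring A): if the iron hydride only reduces the isopropenyl group, set out from 6. Markovnikov addition of HBr (HBr, AcOH, 0 °C) gives the tertiary bromide F1. Slow addition of Bu3SnH with AIBN in PhH at 80 °C then generates the same C4 radical under chain conditions and closes ring A, coming back to the route at 7.

Step 10 (hindered vinyllithium plus epoxide): if 15 does not open 14, change to a cross-coupling that sets out from 8 and 13. Ketone 8 is silylated (Et3SiCl, imidazole) to the silyl ether F2 and converted with KN(SiMe3)2 and PhNTf2 into the enol triflate F3. Diol 13 gives the iodohydrin F4 (I2, PPh3, imidazole), which is silylated to the silylated iodide F5 and turned by zinc insertion (Zn, LiCl, THF) into the alkylzinc iodide F6. Negishi coupling of F3 with F6 (Pd(PPh3)4, zerovalent palladium, THF, 50 °C) gives 17 directly, so the fallback comes back to the route at 17 and step 11 is not needed.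

Step 12 (hydroboration of the tetrasubstituted alkene): if regio- or face selectivity is poor, set out from 17. mCPBA (NaHCO3, CH2Cl2, 0 °C) epoxidises the electron-rich alkene from the open α face to give the 8α,9α-epoxide F7. Reductive opening with Cp2TiCl (trivalent titanium, made in the flask from Cp2TiCl2 and Mn) and 1,4-cyclohexadiene in THF breaks the C9–O bond, and hydrogen-atom transfer to the C9 radical from the α face gives 18, where the fallback comes back to the route (the acid treatment of step 12 then gives 19).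

**Further compounds**

F1 | step 4 | 2-bromopropan-2-yl analogue of 6 (HBr adduct of the isopropenyl group) | CC1=CC[C@@H](C(C)(C)Br)[C@](CO)(CC(=C)S(=O)(=O)c2ccccc2)C1=O
F2 | step 10 | triethylsilyl ether of 8 | CC1CC[C@H]2C(C)(C)CCC[C@]2(CO[Si](CC)(CC)CC)C1=O
F3 | step 10 | C9 enol triflate of F2 | CC1=C(OS(=O)(=O)C(F)(F)F)[C@@]2(CO[Si](CC)(CC)CC)CCCC(C)(C)[C@@H]2CC1
F4 | step 10 | (S)-1-iodo-3,3-dimethoxybutan-2-ol | COC(C)(OC)[C@H](O)CI
F5 | step 10 | triethylsilyl ether of F4 | COC(C)(OC)[C@H](O[Si](CC)(CC)CC)CI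
F6 | step 10 | alkylzinc iodide from F5 | COC(C)(OC)[C@H](O[Si](CC)(CC)CC)C[Zn]I
F7 | step 12 | 8α,9α-epoxide of 17 | COC(C)(OC)[C@H](O[Si](CC)(CC)CC)C[C@]13[C@@]2(CO[Si](CC)(CC)CC)CCCC(C)(C)[C@@H]2CC[C@@]1(C)O3
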